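**Plan**
- The last disconnections return the C6 methyl ether and the C7 hydroxyl to a 6,7-diol and then to its bis(benzyl) ether.
- Ring C is then opened at three bonds at once: O1–C8a, C4–C4a and O1–C2. This leaves a symmetric 4,5-bis(benzyloxy)benzyne (stored as its ortho-silylaryl triflate) and 3-(3,4,5-trimethoxyphenyl)propiolic acid.
- Enabling feature: in ring A, O1 on C8a and the acyl carbon C4 on C4a are ortho neighbours, and the C6 and C7 oxygens lie mirror-symmetrically about the C4a–C8a bond. A symmetric aryne can therefore accept both bonds with no regiochemical question.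
- Forward: rings A and B arrive intact (triflate in three steps from 3,4-bis(benzyloxy)benzaldehyde, acid in one step from the aryl acetylene and CO2). Ring C forms in the aryne step. Four closing steps tell O7 from O6 through the higher acidity of the hydroxyl para to C4=O.
- Stereochemistry: the target is achiral with no stereocentre, so nothing has to be set or preserved.

Key step: step 5

Remark: compounds 1 and 9 are taken as commercial. No compound of the main route carries a stereocentre, so its SMILES strings need no stereodescriptors.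

**Route**

Step 1
Reactants: 1 3,4-bis(benzyloxy)benzaldehyde
Product: 3 3,4-bis(benzyloxy)phenol, via formate ester 2 (not isolated)
Conditions: mCPBA (1.3 equiv), CH2Cl2, 0 °C to rt; aq NaHCO3 wash; then K2CO3 (cat.), MeOH, rt
Reagents that add atoms: 3-chloroperoxybenzoic acid (mCPBA), O=C(OO)c1cccc(Cl)c1
Why: Dakin-type Baeyer–Villiger oxidation, in which the electron-rich aryl group migrates to oxygen and the aryl formate is then methanolysed under mild base that leaves benzyl ethers untouched.

Step 2
Reactants: 3 3,4-bis(benzyloxy)phenol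
Product: 4 4,5-bis(benzyloxy)-2-bromophenol
Conditions: NBS (1.0 equiv), MeCN, −20 to 0 °C
Reagents that add atoms: N-bromosuccinimide, O=C1CCC(=O)N1Br
Why: Electrophilic aromatic bromination should go to the one unhindered position that is ortho to the hydroxyl and para to a benzyloxy group, since the para position is blocked and the other ortho position is flanked by two oxygens.

Step 3
Reactants: 4 4,5-bis(benzyloxy)-2-bromophenol
Product: 8 4,5-bis(benzyloxy)-2-(trimethylsilyl)phenyl trifluoromethanesulfonate, via aryl trimethylsilyl ether 5 (not isolated), via aryllithium 6 (not isolated), via lithium 2-silylphenoxide 7 (not isolated)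
Conditions: HMDS, THF, reflux, then evaporate; n-BuLi (1.1 equiv), THF, −100 to −80 °C; Tf2O (1.2 equiv), −100 °C to rt
Reagents that add atoms: hexamethyldisilazane, C[Si](C)(C)N[Si](C)(C)C; trifluoromethanesulfonic anhydride, O=S(=O)(OS(=O)(=O)C(F)(F)F)C(F)(F)F
Why: This is the standard one-pot entry to ortho-silylaryl triflates (O-silylation, bromine–lithium exchange, retro-Brook 1,3 O-to-C silyl shift, O-triflation), and exchange at −100 °C should outpace any metalation of the benzyl ethers.

Step 4
Reactants: 9 5-ethynyl-1,2,3-trimethoxybenzene; 10 carbon dioxide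
Product: 12 3-(3,4,5-trimethoxyphenyl)propiolic acid, via lithium acetylide 11 (not isolated)
Conditions: n-BuLi (1.05 equiv), THF, −78 °C; dry CO2, −78 °C to rt; aq HCl
Reagents that add atoms: none
Why: Carboxylation of a lithium acetylide with CO2 is a dependable way to arylpropiolic acids, and the methyl ethers are inert to it.

Step 5
Reactants: 8 4,5-bis(benzyloxy)-2-(trimethylsilyl)phenyl trifluoromethanesulfonate; 12 3-(3,4,5-trimethoxyphenyl)propiolic acid
Product: 15 6,7-bis(benzyloxy)-2-(3,4,5-trimethoxyphenyl)-4H-chromen-4-one, via aryne 13 (not isolated), via ortho-hydroxyaryl ynone 14 (not isolated)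
Conditions: 8 (1.5 equiv), 12 (1.0 equiv), CsF (4 equiv, dried), dry THF, sealed tube, 125 °C
Reagents that add atoms: none
Why: Fluoride removes the silyl group of 8 and triflate departs to give the symmetric aryne 13; the cesium carboxylate of 12 adds through oxygen, and the resulting ortho aryl anion attacks its own ester carbonyl through a four-membered alkoxide that collapses to the ortho-acyl phenoxide 14, forming O1–C8a and C4–C4a with one acid oxygen becoming O1 and the other staying on C4. The closest known reaction type is the insertion of arynes into the C–O bond of carboxylic acids to give ortho-hydroxyaryl ketones, which with alkynoic acids carries on to chromones and flavones. Ring C closes by 6-endo-dig oxa-Michael addition of the phenoxide to the β-carbon (C2) of the ynone, and the proton that the acid brought in ends up on C3. No stereocentre is formed. The step needs regiocontrol on the aryne, acyl transfer ahead of protonation of the aryl anion, and 6-endo rather than 5-exo closure: the first is settled by the mirror symmetry of 13, the second should be favoured by dry THF at high temperature with excess CsF and the carbonyl held next to the anion, and the third by the β-carbon being the electrophilic site of the ynone under aprotic conditions without a metal catalyst.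

Step 6
Reactants: 15 6,7-bis(benzyloxy)-2-(3,4,5-trimethoxyphenyl)-4H-chromen-4-one
Product: 16 6,7-dihydroxy-2-(3,4,5-trimethoxyphenyl)-4H-chromen-4-one
Conditions: H2 (1 atm), 10% Pd/C, THF/MeOH, rt
Reagents that add atoms: none
Why: Catalytic hydrogenolysis of aryl benzyl ethers should leave the methyl ethers alone and spare the C2–C3 double bond, which is part of a vinylogous ester and is not readily reduced at 1 atm.

Step 7
Reactants: 16 6,7-dihydroxy-2-(3,4,5-trimethoxyphenyl)-4H-chromen-4-one
Product: 17 7-(benzyloxy)-6-hydroxy-2-(3,4,5-trimethoxyphenyl)-4H-chromen-4-one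
Conditions: BnBr (1.05 equiv), K2CO3 (1.1 equiv), DMF, 0 °C to rt
Reagents that add atoms: benzyl bromide, BrCc1ccccc1
Why: Site-selective Williamson etherification, because the C7 hydroxyl is para to the C4 carbonyl and much more acidic than the C6 hydroxyl, so one equivalent of weak base should form and alkylate only the 7-phenoxide, as is usual for 6,7-dihydroxy-coumarins and -flavones.

Step 8
Reactants: 17 7-(benzyloxy)-6-hydroxy-2-(3,4,5-trimethoxyphenyl)-4H-chromen-4-one
Product: 18 7-(benzyloxy)-6-methoxy-2-(3,4,5-trimethoxyphenyl)-4H-chromen-4-one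
Conditions: MeI (1.5 equiv), K2CO3 (1.5 equiv), DMF, 40 °C
Reagents that add atoms: iodomethane, CI
Why: Williamson methylation of the only remaining phenol, with no competing nucleophilic site in the molecule.

Step 9
Reactants: 18 7-(benzyloxy)-6-methoxy-2-(3,4,5-trimethoxyphenyl)-4H-chromen-4-one
Product: 19 Prosogerin D, 7-hydroxy-6-methoxy-2-(3,4,5-trimethoxyphenyl)-4H-chromen-4-one
Conditions: H2 (1 atm), 10% Pd/C, THF/MeOH, rt
Reagents that add atoms: none
Why: Hydrogenolysis of the single benzyl ether under the conditions of step 6 should release the C7 hydroxyl and leave the four methyl ethers and the chromone untouched.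

**Compound list**

1 | 3,4-bis(benzyloxy)benzaldehyde | O=Cc1ccc(OCc2ccccc2)c(OCc2ccccc2)c1 | starting material
2 | 3,4-bis(benzyloxy)phenyl formate | O=COc1ccc(OCc2ccccc2)c(OCc2ccccc2)c1 | intermediate (not isolated)
3 | 3,4-bis(benzyloxy)phenol | Oc1ccc(OCc2ccccc2)c(OCc2ccccc2)c1 | intermediate
4 | 4,5-bis(benzyloxy)-2-bromophenol | Oc1cc(OCc2ccccc2)c(OCc2ccccc2)cc1Br | intermediate
5 | [4,5-bis(benzyloxy)-2-bromophenoxy]trimethylsilane | C[Si](C)(C)Oc1cc(OCc2ccccc2)c(OCc2ccccc2)cc1Br | intermediate (not isolated)
6 | [4,5-bis(benzyloxy)-2-(trimethylsilyloxy)phenyl]lithium | C[Si](C)(C)Oc1cc(OCc2ccccc2)c(OCc2ccccc2)cc1[Li] | intermediate (not isolated)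
7 | lithium 4,5-bis(benzyloxy)-2-(trimethylsilyl)phenoxide | [Li+].[O-]c1cc(OCc2ccccc2)c(OCc2ccccc2)cc1[Si](C)(C)C | intermediate (not isolated)
8 | 4,5-bis(benzyloxy)-2-(trimethylsilyl)phenyl trifluoromethanesulfonate | C[Si](C)(C)c1cc(OCc2ccccc2)c(OCc2ccccc2)cc1OS(=O)(=O)C(F)(F)F | intermediate (aryne precursor of the key step)
9 | 5-ethynyl-1,2,3-trimethoxybenzene | C#Cc1cc(OC)c(OC)c(OC)c1 | starting material
10 | carbon dioxide | O=C=O | starting material
11 | lithium (3,4,5-trimethoxyphenyl)acetylide | [Li]C#Cc1cc(OC)c(OC)c(OC)c1 | intermediate (not isolated)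
12 | 3-(3,4,5-trimethoxyphenyl)propiolic acid | O=C(O)C#Cc1cc(OC)c(OC)c(OC)c1 | intermediate (acid partner of the key step)
13 | 4,5-bis(benzyloxy)benzyne | C1#CC=C(OCc2ccccc2)C(OCc2ccccc2)=C1 | intermediate (not isolated)
14 | 1-[4,5-bis(benzyloxy)-2-hydroxyphenyl]-3-(3,4,5-trimethoxyphenyl)prop-2-yn-1-one (present as its cesium phenoxide) | O=C(C#Cc1cc(OC)c(OC)c(OC)c1)c1cc(OCc2ccccc2)c(OCc2ccccc2)cc1O | intermediate (not isolated)
15 | 6,7-bis(benzyloxy)-2-(3,4,5-trimethoxyphenyl)-4H-chromen-4-one | O=c1cc(-c2cc(OC)c(OC)c(OC)c2)oc2cc(OCc3ccccc3)c(OCc3ccccc3)cc12 | intermediate (product of the key step)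
16 | 6,7-dihydroxy-2-(3,4,5-trimethoxyphenyl)-4H-chromen-4-one | O=c1cc(-c2cc(OC)c(OC)c(OC)c2)oc2cc(O)c(O)cc12 | intermediate
17 | 7-(benzyloxy)-6-hydroxy-2-(3,4,5-trimethoxyphenyl)-4H-chromen-4-one | O=c1cc(-c2cc(OC)c(OC)c(OC)c2)oc2cc(OCc3ccccc3)c(O)cc12 | intermediate
18 | 7-(benzyloxy)-6-methoxy-2-(3,4,5-trimethoxyphenyl)-4H-chromen-4-one | O=c1cc(-c2cc(OC)c(OC)c(OC)c2)oc2cc(OCc3ccccc3)c(OC)cc12 | intermediate
19 | Prosogerin D, 7-hydroxy-6-methoxy-2-(3,4,5-trimethoxyphenyl)-4H-chromen-4-one | COc1cc2c(=O)cc(-c3cc(OC)c(OC)c(OC)c3)oc2cc1O | target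

**Step count**
Total: 9 steps. Longest linear sequence: 8 steps (1, 2, 3, 5, 6, 7, 8, 9); the acid branch contributes step 4.

**Steps most likely to fail**

Step 5. The ortho aryl anion may be protonated before it reaches the ester carbonyl, so that only O-arylation occurs. The cesium arylpropiolate may lose CO2 at 125 °C, fluoride or carboxylate may add to the alkynoate, or the ynone phenoxide may close 5-exo. The fallback keeps the aryne C–O insertion but runs it one oxidation level lower. It sets out from triflate 8, which is heated under the same CsF/THF conditions with commercial (E)-3,4,5-trimethoxycinnamic acid; this acid does not decarboxylate readily and offers no 5-exo path. Insertion should give the cesium salt of (E)-1-[4,5-bis(benzyloxy)-2-hydroxyphenyl]-3-(3,4,5-trimethoxyphenyl)prop-2-en-1-one F1, which should close by 6-endo-trig oxa-Michael addition to racemic 6,7-bis(benzyloxy)-2-(3,4,5-trimethoxyphenyl)chroman-4-one F2. Dehydrogenation with catalytic I2 in DMSO at about 120 °C then comes back to the route at flavone 15.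

Step 3. The labile O–Si bond may be hydrolysed before the exchange, the aryllithium may be protonated, the O-to-C silyl migration may stay incomplete, or a benzylic CH2 may be metalated. The fallback makes the C–Si bond by direct electrophilic silylation of a stably protected phenol, so no migration is needed. It sets out from bromophenol 4: allyl bromide and K2CO3 in acetone should give 1-(allyloxy)-4,5-bis(benzyloxy)-2-bromobenzene F3. Bromine–lithium exchange with n-BuLi in THF at −78 °C and trapping with Me3SiCl should give [2-(allyloxy)-4,5-bis(benzyloxy)phenyl]trimethylsilane F4. Pd(PPh3)4 with morpholine removes the allyl group under neutral conditions to give 4,5-bis(benzyloxy)-2-(trimethylsilyl)phenol F5. Tf2O and pyridine in CH2Cl2 at 0 °C then come back to the route at triflate 8.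

Step 7. Discrimination between the two phenols may be insufficient, with alkylation at O6 or at both oxygens. Double alkylation only regenerates 15, which can be sent through step 6 again. The fallback inverts the logic: instead of protecting the more acidic hydroxyl, it alkylates the more nucleophilic oxide of the dianion. It sets out from diol 16: NaH (2.2 equiv) in DMF at 0 °C should give disodium 4-oxo-2-(3,4,5-trimethoxyphenyl)-4H-chromene-6,7-diolate F6. In F6 the 7-oxide is delocalised into the C4 carbonyl and the 6-oxide is the localised, more reactive one, as in the dianions of 3,4-dihydroxybenzaldehyde and its esters. One equivalent of MeI should then methylate O6, and acidic work-up arrives directly at target 19, bypassing 17 and 18.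

**Further compounds**

F1 | step 5 | (E)-1-[4,5-bis(benzyloxy)-2-hydroxyphenyl]-3-(3,4,5-trimethoxyphenyl)prop-2-en-1-one | O=C(/C=C/c1cc(OC)c(OC)c(OC)c1)c1cc(OCc2ccccc2)c(OCc2ccccc2)cc1O
F2 | step 5 | racemic 6,7-bis(benzyloxy)-2-(3,4,5-trimethoxyphenyl)chroman-4-one | O=C1CC(c2cc(OC)c(OC)c(OC)c2)Oc2cc(OCc3ccccc3)c(OCc3ccccc3)cc12
F3 | step 3 | 1-(allyloxy)-4,5-bis(benzyloxy)-2-bromobenzene | C=CCOc1cc(OCc2ccccc2)c(OCc2ccccc2)cc1Br
F4 | step 3 | [2-(allyloxy)-4,5-bis(benzyloxy)phenyl]trimethylsilane | C=CCOc1cc(OCc2ccccc2)c(OCc2ccccc2)cc1[Si](C)(C)C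
F5 | step 3 | 4,5-bis(benzyloxy)-2-(trimethylsilyl)phenol | C[Si](C)(C)c1cc(OCc2ccccc2)c(OCc2ccccc2)cc1O
F6 | step 7 | disodium 4-oxo-2-(3,4,5-trimethoxyphenyl)-4H-chromene-6,7-diolate | [Na+].[Na+].[O-]c1cc2oc(-c3cc(OC)c(OC)c(OC)c3)cc(=O)c2cc1[O-]
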